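The route disconnects the five-membered ring (C9–C10–C11–C12–C20) at its trans ring-fusion pair, quaternary C12 (methyl C13) and C20–H. In one operation on 2-methylcyclopent-2-enone, a copper-catalysed asymmetric conjugate addition attaches the ketal-masked oxobutyl arm (C19–C16–C17–C18) to C20 and the enolate is allylated at C12 (C14–C15) from the opposite face; the precursors are the achiral enone, a ketal Grignard reagent and allyl bromide. The C11 carbonyl then relays chirality to C9 (reagent-controlled reduction, [2,3]-Wittig–Still shift), a Felkin-controlled Grignard addition sets C7, and a late aldol condensation of the C15 aldehyde with the C17 ketone closes the acetylcyclohexene.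

Key step: step 2

Remark on labels: carbons are labelled C1–C20 in the order in which they are written in the target SMILES; β is the face of the five-membered ring that carries the C13 methyl group, α the opposite face.
Assumption: both enantiomers of the ferrocenyl diphosphine ligand are available, and the one that gives (R)-configured C20 in enolate 5 is used.

Step 1
Reactants: 1 2-(2-bromoethyl)-2-methyl-1,3-dioxolane
Product: 2 [2-(2-methyl-1,3-dioxolan-2-yl)ethyl]magnesium bromide
Conditions: Mg turnings (I2-activated), THF, 25–30 °C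
Reagents that add atoms: magnesium [Mg]
Why: Grignard formation by insertion of magnesium into the primary C–Br bond is standard for this ketal-protected homoenolate equivalent, the dioxolane is inert to the organomagnesium, and no stereocentre is involved.

Step 2
Reactants: 2 [2-(2-methyl-1,3-dioxolan-2-yl)ethyl]magnesium bromide; 3 2-methylcyclopent-2-en-1-one; 4 allyl bromide
Product: 6 (2R,3R)-2-allyl-2-methyl-3-[2-(2-methyl-1,3-dioxolan-2-yl)ethyl]cyclopentan-1-one, via magnesium enolate 5 (not isolated)
Conditions: CuBr·SMe2 (5 mol %), Josiphos-type ferrocenyl diphosphine (6 mol %), tBuOMe, −78 °C, slow addition of 2; then 4, DMPU, −78 → 0 °C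
Reagents that add atoms: none
Why: The Grignard reagent transmetalates to the chiral copper–diphosphine complex, which binds the enone as a π-complex and delivers the alkyl group to the β-carbon C20 (C19–C20 bond) by oxidative addition and reductive elimination, releasing the regiodefined tetrasubstituted magnesium enolate 5; allyl bromide, activated by DMPU, then alkylates C12 (C12–C14 bond) in an SN2 step. The closest known reaction type is the copper-catalysed asymmetric conjugate addition of Grignard reagents to 2-substituted cycloalkenones with in situ enolate alkylation. No ring is closed in this step. C20 is set by the ligand, and C12 is set by the substrate, because the electrophile approaches the planar enolate anti to the new C20 arm, which should give the trans (2R,3R) relation that later becomes the trans ring fusion. The step needs 1,4- over 1,2-addition, secured by the copper catalyst at −78 °C with slow Grignard addition, and clean mono-C-allylation, secured because the enolate is formed regiospecifically at C12 and meets a reactive allylic halide in the presence of DMPU before proton transfer can occur.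

Step 3
Reactants: 6 (2R,3R)-2-allyl-2-methyl-3-[2-(2-methyl-1,3-dioxolan-2-yl)ethyl]cyclopentan-1-one
Product: 8 2-{(1R,2R)-1-methyl-2-[2-(2-methyl-1,3-dioxolan-2-yl)ethyl]-5-oxocyclopentyl}acetaldehyde, via ozonide 7 (not isolated)
Conditions: O3, CH2Cl2, −78 °C; then PPh3, −78 °C → rt
Reagents that add atoms: ozone [O-][O+]=O
Why: Ozonolysis (cycloaddition, cycloreversion and recombination to the 1,2,4-trioxolane, then reductive cleavage by PPh3) cuts the only C=C bond to the C15 aldehyde, while ketone and ketal are untouched and no stereocentre is affected.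

Step 4
Reactants: 8 2-{(1R,2R)-1-methyl-2-[2-(2-methyl-1,3-dioxolan-2-yl)ethyl]-5-oxocyclopentyl}acetaldehyde
Product: 9 (2R,3R)-2-(1,3-dioxolan-2-ylmethyl)-2-methyl-3-[2-(2-methyl-1,3-dioxolan-2-yl)ethyl]cyclopentan-1-one
Conditions: TMSOCH2CH2OTMS, TMSOTf (cat.), CH2Cl2, −78 °C
Reagents that add atoms: 1,2-bis(trimethylsilyloxy)ethane C[Si](C)(C)OCCO[Si](C)(C)C
Why: TMSOTf-catalysed silyl-transfer acetalisation at −78 °C is chemoselective for the aldehyde over the hindered α-quaternary cyclopentanone and masks C15 against the later hydrogenation and organometallic steps.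

Step 5
Reactants: 9 (2R,3R)-2-(1,3-dioxolan-2-ylmethyl)-2-methyl-3-[2-(2-methyl-1,3-dioxolan-2-yl)ethyl]cyclopentan-1-one
Product: 11 (4S,5R)-5-(1,3-dioxolan-2-ylmethyl)-5-methyl-4-[2-(2-methyl-1,3-dioxolan-2-yl)ethyl]cyclopent-2-en-1-one, via silyl enol ether 10 (not isolated)
Conditions: LDA, TMSCl, THF, −78 °C; then Pd(OAc)2 (1.1 equiv), MeCN, rt
Reagents that add atoms: chlorotrimethylsilane C[Si](C)(C)Cl (silyl group kept in 10 only)
Why: Saegusa–Ito oxidation: C10 is the only enolisable position of 9 (C12 is quaternary), so deprotonation with in situ silylation gives a single silyl enol ether, and palladation followed by β-hydride elimination of a C9 hydrogen gives the C9=C10 enone without touching C12 or C20.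

Step 6
Reactants: 11 (4S,5R)-5-(1,3-dioxolan-2-ylmethyl)-5-methyl-4-[2-(2-methyl-1,3-dioxolan-2-yl)ethyl]cyclopent-2-en-1-one
Product: 12 (1R,4S,5R)-5-(1,3-dioxolan-2-ylmethyl)-5-methyl-4-[2-(2-methyl-1,3-dioxolan-2-yl)ethyl]cyclopent-2-en-1-ol
Conditions: (S)-2-methyl-CBS-oxazaborolidine (15 mol %), catecholborane, toluene, −78 °C
Reagents that add atoms: none
Why: Corey–Bakshi–Shibata 1,2-reduction under catalyst control: the carbonyl binds to the oxazaborolidine boron anti to the quaternary C12 (large group) and hydride is delivered to the α face of C11, which should give the (R)-configured 11β-alcohol whatever small bias the substrate has.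

Step 7
Reactants: 12 (1R,4S,5R)-5-(1,3-dioxolan-2-ylmethyl)-5-methyl-4-[2-(2-methyl-1,3-dioxolan-2-yl)ethyl]cyclopent-2-en-1-ol
Product: 13 tributyl({[(1R,4S,5R)-5-(1,3-dioxolan-2-ylmethyl)-5-methyl-4-[2-(2-methyl-1,3-dioxolan-2-yl)ethyl]cyclopent-2-en-1-yl]oxy}methyl)stannane
Conditions: KH, 18-crown-6 (cat.), Bu3SnCH2I, THF, 0 °C → rt
Reagents that add atoms: (iodomethyl)tributylstannane CCCC[Sn](CCCC)(CCCC)CI
Why: Williamson etherification of the potassium alkoxide with the reactive primary iodide installs the tin handle for the sigmatropic shift with retention at C11.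

Step 8
Reactants: 13 tributyl({[(1R,4S,5R)-5-(1,3-dioxolan-2-ylmethyl)-5-methyl-4-[2-(2-methyl-1,3-dioxolan-2-yl)ethyl]cyclopent-2-en-1-yl]oxy}methyl)stannane
Product: 15 [(1S,4S,5S)-4-(1,3-dioxolan-2-ylmethyl)-4-methyl-5-[2-(2-methyl-1,3-dioxolan-2-yl)ethyl]cyclopent-2-en-1-yl]methanol, via alkoxymethyllithium 14 (not isolated)
Conditions: n-BuLi, THF, −78 → −20 °C
Reagents that add atoms: n-butyllithium [Li]CCCC (lithium kept in 14 only)
Why: Wittig–Still [2,3]-sigmatropic rearrangement: tin–lithium exchange gives 14, whose carbanion carbon bonds to C9 suprafacially through a five-membered envelope transition state, so the β configuration of the C11 oxygen is transferred to a 9β-hydroxymethyl group (C7) while the double bond moves to C10=C11.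

Step 9
Reactants: 15 [(1S,4S,5S)-4-(1,3-dioxolan-2-ylmethyl)-4-methyl-5-[2-(2-methyl-1,3-dioxolan-2-yl)ethyl]cyclopent-2-en-1-yl]methanol
Product: 16 [(1S,2S,3R)-3-(1,3-dioxolan-2-ylmethyl)-3-methyl-2-[2-(2-methyl-1,3-dioxolan-2-yl)ethyl]cyclopentyl]methanol
Conditions: H2 (1 atm), Pd/C, EtOAc, rt
Reagents that add atoms: none
Why: Heterogeneous catalytic hydrogenation saturates the only C=C bond (C10=C11) without creating or disturbing a stereocentre, and both acetals are stable under neutral conditions.

Step 10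
Reactants: 16 [(1S,2S,3R)-3-(1,3-dioxolan-2-ylmethyl)-3-methyl-2-[2-(2-methyl-1,3-dioxolan-2-yl)ethyl]cyclopentyl]methanol
Product: 17 (1S,2S,3R)-3-(1,3-dioxolan-2-ylmethyl)-3-methyl-2-[2-(2-methyl-1,3-dioxolan-2-yl)ethyl]cyclopentane-1-carboxylic acid
Conditions: TEMPO (cat.), NaOCl (cat.), NaClO2, MeCN/phosphate buffer (pH 6.7), 35 °C
Reagents that add atoms: sodium chlorite [Na+].[O-]Cl=O
Why: TEMPO-catalysed oxidation with NaClO2 as terminal oxidant takes the primary alcohol through the aldehyde to the acid under buffered conditions that spare both dioxolanes and should not epimerise C9.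

Step 11
Reactants: 17 (1S,2S,3R)-3-(1,3-dioxolan-2-ylmethyl)-3-methyl-2-[2-(2-methyl-1,3-dioxolan-2-yl)ethyl]cyclopentane-1-carboxylic acid
Product: 18 1-[(1S,2S,3R)-3-(1,3-dioxolan-2-ylmethyl)-3-methyl-2-[2-(2-methyl-1,3-dioxolan-2-yl)ethyl]cyclopentyl]ethan-1-one
Conditions: MeLi (2.5 equiv), THF, 0 °C; inverse quench into aq. NH4Cl
Reagents that add atoms: methyllithium [Li]C
Why: Addition of methyllithium to the lithium carboxylate gives a dilithio gem-diolate that collapses to the methyl ketone (C7=O, C8) only on work-up (classical ketone synthesis from carboxylic acids), so over-addition is avoided and C9 is untouched.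

Step 12
Reactants: 19 3-chloropropanoyl chloride
Product: 20 3-chloro-N-methoxy-N-methylpropanamide
Conditions: MeNH(OMe)·HCl, pyridine (2.2 equiv), CH2Cl2, 0 °C
Reagents that add atoms: N,O-dimethylhydroxylamine hydrochloride CNOC.Cl
Why: N-acylation of the hydroxylamine by the acid chloride gives the Weinreb amide, and pyridine at 0 °C is too weak a base to eliminate HCl from the β-chloro amide.

Step 13
Reactants: 20 3-chloro-N-methoxy-N-methylpropanamide
Product: 21 5-chloro-2-methylpent-1-en-3-one
Conditions: isopropenylmagnesium bromide, THF, −20 → 0 °C; cold aq. NH4Cl quench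
Reagents that add atoms: isopropenylmagnesium bromide C=C(C)[Mg]Br
Why: Weinreb ketone synthesis: the chelated tetrahedral magnesium intermediate survives until the cold quench, so only one isopropenyl group (C1–C3) is added and the base-sensitive β-chloro enone is released only on work-up.

Step 14
Reactants: 21 5-chloro-2-methylpent-1-en-3-one
Product: 22 (3S)-5-chloro-2-methylpent-1-en-3-ol
Conditions: (R)-2-methyl-CBS-oxazaborolidine (15 mol %), catecholborane, toluene, −78 °C
Reagents that add atoms: none
Why: Corey–Bakshi–Shibata reduction: the α-branched alkenyl group acts as the large substituent, so the (R)-catalyst should deliver hydride to give the (S)-allylic alcohol (C4), and the low temperature prevents hydroboration of the alkene.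

Step 15
Reactants: 22 (3S)-5-chloro-2-methylpent-1-en-3-ol
Product: 23 {[(3S)-5-chloro-2-methylpent-1-en-3-yl]oxy}triethylsilane
Conditions: TESCl, imidazole, CH2Cl2, 0 °C
Reagents that add atoms: chlorotriethylsilane CC[Si](CC)(CC)Cl
Why: Silylation protects the secondary allylic alcohol as an ether that tolerates Grignard formation and is later removed by the same aqueous acid that opens the dioxolanes.

Step 16
Reactants: 23 {[(3S)-5-chloro-2-methylpent-1-en-3-yl]oxy}triethylsilane; 18 1-[(1S,2S,3R)-3-(1,3-dioxolan-2-ylmethyl)-3-methyl-2-[2-(2-methyl-1,3-dioxolan-2-yl)ethyl]cyclopentyl]ethan-1-one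
Product: 25 (2S,5S)-2-[(1S,2S,3R)-3-(1,3-dioxolan-2-ylmethyl)-3-methyl-2-[2-(2-methyl-1,3-dioxolan-2-yl)ethyl]cyclopentyl]-6-methyl-5-[(triethylsilyl)oxy]hept-6-en-2-ol, via Grignard reagent 24 (not isolated)
Conditions: Mg (I2-activated), THF, 50 °C; then 18, LaCl3·2LiCl (30 mol %), THF, −78 → 0 °C
Reagents that add atoms: magnesium [Mg] (kept in 24 only)
Why: Grignard addition to the methyl ketone under Felkin–Anh control: the nucleophile approaches anti to the C9–C20 bond (C20, the branched ring carbon bearing the cis arm, is the large group) with the carbonyl oxygen on the side of C10, which should give the (7S) tertiary alcohol, as 20-oxo steroids do with alkyl Grignard reagents; LaCl3·2LiCl suppresses enolisation and hence epimerisation at C9.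

Step 17
Reactants: 25 (2S,5S)-2-[(1S,2S,3R)-3-(1,3-dioxolan-2-ylmethyl)-3-methyl-2-[2-(2-methyl-1,3-dioxolan-2-yl)ethyl]cyclopentyl]-6-methyl-5-[(triethylsilyl)oxy]hept-6-en-2-ol
Product: 27 1-[(3S,3aS,7aR)-3-[(2S,5S)-2,5-dihydroxy-6-methylhept-6-en-2-yl]-7a-methyl-2,3,3a,4,7,7a-hexahydro-1H-inden-5-yl]ethan-1-one, via keto aldehyde 26 (not isolated)
Conditions: 1 M HCl, THF, rt; then KOH, MeOH, rt
Reagents that add atoms: water O
Why: Aqueous acid hydrolyses both dioxolanes and the silyl ether, and base then drives the intramolecular aldol condensation in which C16, the more substituted α-carbon of the methyl ketone, attacks the C15 aldehyde (six-membered ring, C15–C16 bond) and dehydrates to the conjugated acetylcyclohexene; the trans ring fusion is already fixed by C12 and C20, so no stereocentre is created.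

Step 18
Reactants: 27 1-[(3S,3aS,7aR)-3-[(2S,5S)-2,5-dihydroxy-6-methylhept-6-en-2-yl]-7a-methyl-2,3,3a,4,7,7a-hexahydro-1H-inden-5-yl]ethan-1-one
Product: 28 (3S,6S)-6-[(1S,3aR,7aS)-6-acetyl-3a-methyl-2,3,3a,4,7,7a-hexahydro-1H-inden-1-yl]-6-hydroxy-2-methylhept-1-en-3-yl acetate
Conditions: Ac2O, pyridine, DMAP (cat.), CH2Cl2, 0 °C
Reagents that add atoms: acetic anhydride CC(=O)OC(C)=O
Why: DMAP-catalysed acylation esterifies the secondary allylic C4 hydroxyl with retention, while the tertiary C7 hydroxyl is too hindered to react at 0 °C.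

Compound list
1 | 2-(2-bromoethyl)-2-methyl-1,3-dioxolane | CC1(CCBr)OCCO1 | starting material
2 | [2-(2-methyl-1,3-dioxolan-2-yl)ethyl]magnesium bromide | CC1(CC[Mg]Br)OCCO1 | intermediate
3 | 2-methylcyclopent-2-en-1-one | CC1=CCCC1=O | starting material
4 | allyl bromide (3-bromoprop-1-ene) | C=CCBr | starting material
5 | bromomagnesium enolate (C11–OMgBr, C11=C12) of (3R)-2-methyl-3-[2-(2-methyl-1,3-dioxolan-2-yl)ethyl]cyclopentanone, not isolated | C1CC(O[Mg]Br)=C(C)[C@H]1CCC2(C)OCCO2 | intermediate
6 | (2R,3R)-2-allyl-2-methyl-3-[2-(2-methyl-1,3-dioxolan-2-yl)ethyl]cyclopentan-1-one (12β-methyl, 12α-allyl, 20β-arm) | C1CC(=O)[C@](C)(CC=C)[C@H]1CCC2(C)OCCO2 | intermediate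
7 | secondary ozonide (1,2,4-trioxolane) of 6, mixture at the trioxolane carbon, not isolated | C1CC(=O)[C@](C)(CC3OCOO3)[C@H]1CCC2(C)OCCO2 | intermediate
8 | 2-{(1R,2R)-1-methyl-2-[2-(2-methyl-1,3-dioxolan-2-yl)ethyl]-5-oxocyclopentyl}acetaldehyde (C15 aldehyde) | C1CC(=O)[C@](C)(CC=O)[C@H]1CCC2(C)OCCO2 | intermediate
9 | (2R,3R)-2-(1,3-dioxolan-2-ylmethyl)-2-methyl-3-[2-(2-methyl-1,3-dioxolan-2-yl)ethyl]cyclopentan-1-one | C1CC(=O)[C@](C)(CC3OCCO3)[C@H]1CCC2(C)OCCO2 | intermediate
10 | trimethylsilyl enol ether (C10=C11–OSiMe3) of 9, not isolated | C1C=C(O[Si](C)(C)C)[C@](C)(CC3OCCO3)[C@H]1CCC2(C)OCCO2 | intermediate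
11 | (4S,5R)-5-(1,3-dioxolan-2-ylmethyl)-5-methyl-4-[2-(2-methyl-1,3-dioxolan-2-yl)ethyl]cyclopent-2-en-1-one (C11=O, C9=C10) | C1=CC(=O)[C@](C)(CC3OCCO3)[C@H]1CCC2(C)OCCO2 | intermediate
12 | (1R,4S,5R)-5-(1,3-dioxolan-2-ylmethyl)-5-methyl-4-[2-(2-methyl-1,3-dioxolan-2-yl)ethyl]cyclopent-2-en-1-ol (11β-OH) | C1=C[C@@H](O)[C@](C)(CC3OCCO3)[C@H]1CCC2(C)OCCO2 | intermediate
13 | tributyl({[(1R,4S,5R)-5-(1,3-dioxolan-2-ylmethyl)-5-methyl-4-[2-(2-methyl-1,3-dioxolan-2-yl)ethyl]cyclopent-2-en-1-yl]oxy}methyl)stannane | C1=C[C@@H](OC[Sn](CCCC)(CCCC)CCCC)[C@](C)(CC3OCCO3)[C@H]1CCC2(C)OCCO2 | intermediate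
14 | α-alkoxymethyllithium from 13 (C11–O–CH2Li), not isolated | C1=C[C@@H](OC[Li])[C@](C)(CC3OCCO3)[C@H]1CCC2(C)OCCO2 | intermediate
15 | [(1S,4S,5S)-4-(1,3-dioxolan-2-ylmethyl)-4-methyl-5-[2-(2-methyl-1,3-dioxolan-2-yl)ethyl]cyclopent-2-en-1-yl]methanol (9β-CH2OH, C10=C11) | OC[C@H]1C=C[C@](C)(CC3OCCO3)[C@H]1CCC2(C)OCCO2 | intermediate
16 | [(1S,2S,3R)-3-(1,3-dioxolan-2-ylmethyl)-3-methyl-2-[2-(2-methyl-1,3-dioxolan-2-yl)ethyl]cyclopentyl]methanol | OC[C@H]1CC[C@](C)(CC3OCCO3)[C@H]1CCC2(C)OCCO2 | intermediate
17 | (1S,2S,3R)-3-(1,3-dioxolan-2-ylmethyl)-3-methyl-2-[2-(2-methyl-1,3-dioxolan-2-yl)ethyl]cyclopentane-1-carboxylic acid | OC(=O)[C@H]1CC[C@](C)(CC3OCCO3)[C@H]1CCC2(C)OCCO2 | intermediate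
18 | 1-[(1S,2S,3R)-3-(1,3-dioxolan-2-ylmethyl)-3-methyl-2-[2-(2-methyl-1,3-dioxolan-2-yl)ethyl]cyclopentyl]ethan-1-one (9β-acetyl) | CC(=O)[C@H]1CC[C@](C)(CC3OCCO3)[C@H]1CCC2(C)OCCO2 | intermediate
19 | 3-chloropropanoyl chloride | ClCCC(Cl)=O | starting material
20 | 3-chloro-N-methoxy-N-methylpropanamide | ClCCC(=O)N(C)OC | intermediate
21 | 5-chloro-2-methylpent-1-en-3-one | C=C(C)C(=O)CCCl | intermediate
22 | (3S)-5-chloro-2-methylpent-1-en-3-ol | C=C(C)[C@H](CCCl)O | intermediate
23 | {[(3S)-5-chloro-2-methylpent-1-en-3-yl]oxy}triethylsilane | C=C(C)[C@H](CCCl)O[Si](CC)(CC)CC | intermediate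
24 | [(3S)-4-methyl-3-[(triethylsilyl)oxy]pent-4-en-1-yl]magnesium chloride, not isolated | C=C(C)[C@H](CC[Mg]Cl)O[Si](CC)(CC)CC | intermediate
25 | (2S,5S)-2-[(1S,2S,3R)-3-(1,3-dioxolan-2-ylmethyl)-3-methyl-2-[2-(2-methyl-1,3-dioxolan-2-yl)ethyl]cyclopentyl]-6-methyl-5-[(triethylsilyl)oxy]hept-6-en-2-ol | C=C(C)[C@H](CC[C@](C)(O)[C@H]1CC[C@](C)(CC3OCCO3)[C@H]1CCC2(C)OCCO2)O[Si](CC)(CC)CC | intermediate
26 | keto aldehyde: 2-{(1R,2S,3S)-3-[(2S,5S)-2,5-dihydroxy-6-methylhept-6-en-2-yl]-1-methyl-2-(3-oxobutyl)cyclopentyl}acetaldehyde, not isolated | C=C(C)[C@H](CC[C@](C)(O)[C@H]1CC[C@](C)(CC=O)[C@H]1CCC(C)=O)O | intermediate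
27 | 1-[(3S,3aS,7aR)-3-[(2S,5S)-2,5-dihydroxy-6-methylhept-6-en-2-yl]-7a-methyl-2,3,3a,4,7,7a-hexahydro-1H-inden-5-yl]ethan-1-one | C=C(C)[C@H](CC[C@](C)(O)[C@H]1CC[C@]2(C)CC=C(C(C)=O)C[C@@H]12)O | intermediate
28 | (3S,6S)-6-[(1S,3aR,7aS)-6-acetyl-3a-methyl-2,3,3a,4,7,7a-hexahydro-1H-inden-1-yl]-6-hydroxy-2-methylhept-1-en-3-yl acetate (CNP0264549.1) | C=C(C)[C@H](CC[C@](C)(O)[C@H]1CC[C@]2(C)CC=C(C(C)=O)C[C@@H]12)OC(C)=O | target

Total step count: 18 (Grignard reagents 2 and 24 and the other in-flask intermediates are counted within their steps, except step 1).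
Longest linear sequence: 14 steps (steps 1–11, then 16–18); the side-chain arm is steps 12–15 followed by 16–18.

Steps most likely to fail

Step 2. The enantioselectivity may erode because the oxygen-bearing Grignard reagent, which has to be made in THF, competes with the diphosphine for copper. Slow allylation may also allow proton exchange between product and enolate, leading to over-alkylation or loss of the trans relation. The fallback separates the two bond formations. Setting out from 2 and 3, the conjugate addition is run as in step 2, but enolate 5 is trapped at −78 °C with allyl chloroformate to give the allyl enol carbonate F1, which is isolated. Catalytic Pd(PPh3)4 (zerovalent palladium) in THF then effects decarboxylative Tsuji allylation, the allyl group being returned to C12 anti to the C20 arm, and the sequence rejoins the route at 6.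

Step 16. Addition may occur from the unintended face of the C7 carbonyl, or the basic Grignard reagent may enolise the ketone and so epimerise C9. The fallback applies if the facial preference proves to be the reverse of the predicted one: the two C7 substituents are introduced in the opposite order, so that the same preference gives the required configuration. Setting out from acid 17, coupling with N,O-dimethylhydroxylamine (EDC·HCl, DMAP, CH2Cl2) gives the Weinreb amide F2. Grignard reagent 24 converts it into the chain ketone F3, and MeMgBr with LaCl3·2LiCl in THF at −78 °C adds the C8 methyl group, rejoining the route at 25.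

Step 8. The α-alkoxymethyllithium may undergo a [1,2]-shift or be protonated instead of rearranging, because the new bond must form next to the C20 arm; the preceding etherification of the hindered alkoxide may also be slow. The fallback is a carbene [2,3]-shift that needs neither the stannyl ether nor an organolithium. Setting out from alcohol 12, heating with N,N-dimethylformamide dimethyl acetal in xylene at 140 °C (Büchi rearrangement) should give the β,γ-unsaturated dimethylamide F4 with the same suprafacial transfer to C9. Hydrogenation (H2, Pd/C, EtOAc) gives the saturated amide F5, and MeLi in THF at 0 °C converts it into the methyl ketone, rejoining the route at 18.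

Further compounds
F1 | step 2 | allyl (3R)-2-methyl-3-[2-(2-methyl-1,3-dioxolan-2-yl)ethyl]cyclopent-1-en-1-yl carbonate | C1CC(OC(=O)OCC=C)=C(C)[C@H]1CCC2(C)OCCO2
F2 | step 16 | (1S,2S,3R)-3-(1,3-dioxolan-2-ylmethyl)-N-methoxy-N,3-dimethyl-2-[2-(2-methyl-1,3-dioxolan-2-yl)ethyl]cyclopentane-1-carboxamide | CON(C)C(=O)[C@H]1CC[C@](C)(CC3OCCO3)[C@H]1CCC2(C)OCCO2
F3 | step 16 | (4S)-1-[(1S,2S,3R)-3-(1,3-dioxolan-2-ylmethyl)-3-methyl-2-[2-(2-methyl-1,3-dioxolan-2-yl)ethyl]cyclopentyl]-5-methyl-4-[(triethylsilyl)oxy]hex-5-en-1-one | C=C(C)[C@H](CCC(=O)[C@H]1CC[C@](C)(CC3OCCO3)[C@H]1CCC2(C)OCCO2)O[Si](CC)(CC)CC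
F4 | step 8 | (1S,4S,5S)-4-(1,3-dioxolan-2-ylmethyl)-N,N,4-trimethyl-5-[2-(2-methyl-1,3-dioxolan-2-yl)ethyl]cyclopent-2-ene-1-carboxamide | CN(C)C(=O)[C@H]1C=C[C@](C)(CC3OCCO3)[C@H]1CCC2(C)OCCO2
F5 | step 8 | (1S,2S,3R)-3-(1,3-dioxolan-2-ylmethyl)-N,N,3-trimethyl-2-[2-(2-methyl-1,3-dioxolan-2-yl)ethyl]cyclopentane-1-carboxamide | CN(C)C(=O)[C@H]1CC[C@](C)(CC3OCCO3)[C@H]1CCC2(C)OCCO2
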